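Start with the easy count: suppose each Z costs one J, and treat every flask as a J budget.

| setting | Tuesday's | Monday's | Friday's | flask |
|---|---|---|---|---|
| G | 0.050 M | 0.050 M | 0.050 M | 0.050 M |
| D | 0.050 M (fed, over 3.0 s) | 0.050 M (fed, over 3.0 s) | 0.025 M (fed, over 3.0 s) | 0.0500 M (fed, over 3.0 s) |
| J | 0.013 M | 0.050 M | 0.025 M | 0.0250 M |
| X | 50 µM | 50 µM | 50 µM | 50 µM |
| remark | run made earlier; the fed solution adds 0.20 times the starting volume | run made earlier; the fed solution adds 0.20 times the starting volume | run made earlier; the fed solution adds 0.20 times the starting volume | the fed solution adds 0.20 times the starting volume |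
| time |  |  |  | 5.0 min |

| run | time / min | Z / % | G / % |
|---|---|---|---|
| Tuesday's | 0.333 | 10.1 | 89.5 |
| Tuesday's | 0.667 | 14.7 | 85.0 |
| Tuesday's | 1.50 | 18.8 | 81.6 |
| Tuesday's | 4.00 | 20.1 | 81.3 |
| Monday's | 1.00 | 63.5 | 37.2 |
| Monday's | 2.00 | 69.8 | 31.6 |
| Monday's | 3.00 | 70.4 | 29.5 |
| Monday's | 4.00 | 69.9 | 29.9 |
| Friday's | 1.00 | 35.8 | 63.6 |
| Friday's | 2.00 | 42.1 | 58.9 |
| Friday's | 3.00 | 42.6 | 58.1 |
| Friday's | 4.00 | 42.5 | 57.5 |

(standard deviation of a reading: 0.5 percentage points)

- at 5.0 min, what has stopped the reaction, if anything has (all of G has reacted / no working catalyst is left / forward and back rates have come level / it is still moving / J has run out first)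
- Z at 5.0 min, in percent of the G charged

- charges are per starting volume, the dose included; the dosed solution carries all of it
- the reaction counts as stopped when no species that holds the G changes by six tenths of a point or more over the second half of the time

First take the main step by itself. If J served G and nothing else, Z in the new flask would stop at 50.0% of the G charged.

Now add D. Monday's last reading of Z is 69.9%, below the 100% its J allows, with G reading 29.9%. So I let D take the missing J, and that gives the fraction of D used in each run. If G and D compete for J, one ratio should stay steady from run to run. Tuesday reads 3.69, Monday 3.35 and Friday 3.41. Their mean, a reading with the scatter of the runs in it, is 3.48. Call it S, the selectivity factor: the ln of the fraction of G left over the ln of the fraction of D left.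

For the new flask, I take the fraction of G left as the fraction of D left raised to S, and I let the two uses add up to the J charged. Monday's and Tuesday's shares of J in Z suggest a trial Z of 36.8%. One pass through the balance gives 37.7%, and a second gives 37.3%.

Then add the rest, which is time. Friday's run has the J charge of the new flask, and its Z changes by 0.1 percentage points from 3.00 min to 4.00 min, against a scatter of 0.5 points. So I expect the new flask to be level by 5.0 min. My call is J as the limiting reagent, with Z at 37.3%.

The forecast differs: no working catalyst is left, with Z at 39%. Among its grounds: “Each run also approaches its plateau with the same time constant, about 0.5 min, whatever the concentrations.”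

At 5.00 min, the new flask's answer is: J has run out first, with J at 0% of its charge and Z at 36.8%.

    G + X ⇌ Q (K = 150 M⁻¹, k = 80000 M⁻¹ s⁻¹)
    J + Q → X + Z (k = 820 M⁻¹ s⁻¹)
    D + X ⇌ L (K = 21.0 M⁻¹, k = 2500 M⁻¹ s⁻¹)
    J + L → X + E (k = 2200 M⁻¹ s⁻¹)

In the new flask at 0.305 min, J goes to Z 2.7 times as fast as it goes through L to E. At 5.00 min, 100% of the catalyst in the new flask can still turn over. The new flask's own Z and D at 5.00 min give S as 3.23. In the neighbour with 0.20 M of D, the 93% of D left, raised to my S, puts Z at 22.3%, and that neighbour gives 21.9%.

The numbers in the tables were computed for an exercise; noise was put on by code.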